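The constants are made up; the run is a simulation.

Third end groups race first end groups for the second end groups, and each link formed then ages into over-reaction product.

    first end groups + second end groups → links (k1 = 34 /M/h)
    second end groups + third end groups → links of the second sort (k2 = 92 /M/h)
    third end groups + protic impurity → quenched substrate (k3 = 8.8 /M/h)
    links → over-reaction product (k4 = 0.10 /h)

| setting | noon | autumn | dusk | spring | summer |
|---|---|---|---|---|---|
| first end groups | 44 mM (fed, over 4.0 h) | 44 mM (fed, over 1.0 h) | 44 mM | 44 mM | 44 mM |
| second end groups | 44.0 mM | 44.0 mM | 44.0 mM | 44.0 mM | 44.0 mM |
| third end groups | 44.0 mM | 44.0 mM | 44.0 mM (in portions, 3, over 4.0 h) | 44.0 mM | 44.0 mM (fed, over 4.0 h) |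
| protic impurity | 44.0 mM | 44.0 mM | 44.0 mM | 44.0 mM | 44.0 mM |
| time | 20 h | 20 h | 20 h | 20 h | 20 h |
| remark | all else is in the flask from the start; the feed brings no volume worth counting | all else is in the flask from the start; the feed brings no volume worth counting | first portion at the start, last at 4.0 h | everything together at the start | all else is in the flask from the start; the feed brings no volume worth counting |

- the flask that comes out highest in amount of over-reaction product, in percent of the first end groups charged, or "all alike" when all lie within 1.5 percentage points (noon / autumn / dusk / spring / summer / all alike)
- over-reaction product at the end, in percent of the first end groups charged, noon
- over-reaction product at the end, in percent of the first end groups charged, autumn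
- over-reaction product at the end, in percent of the first end groups charged, dusk
- over-reaction product at the end, in percent of the first end groups charged, spring
- over-reaction product at the end, in percent of the first end groups charged, summer

In summer, first and second end groups are charged equally. Each second end group won by third end groups therefore spares one first end group, and links equal the charge less the links of the second sort. Taking first and second end groups to fall together, first end groups stand at the charge over one plus D x, where x is the fraction of feed time and D = 5.98 is the rate constant of link formation times charge times feed time. If every dosed third end group is captured, the two amounts meet where x plus D x squared equals one, at x = 33.4%, which leaves links at 66.6%.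

The weak link is "every": protic impurity also takes third end groups. Replacing falling second end groups by their mean, 22.0 mM, gives a capture rate of 2.02 /h against a quench rate of 0.387 /h. This yields the capture share c, the part of third end groups reaching second end groups rather than protic impurity: 83.9%. The meeting condition becomes c x plus c D x squared equals one, so x = 37.0%, the race lasts 1.48 h, and third end groups win 31.1%. Links born at the race's mean time have aged by 85.4% at the end, so my figure for summer is 58.8%.

In dusk, the first portion of 14.7 mM counts at share c as 12.3 mM captured. Taking the ratio of second to first end groups to decay exponentially, 5.58 mM of second end groups await the next portion at 2.00 h. That portion wins about 3.84 mM, so dusk's links of the second sort reach 16.1 mM, more than summer's 13.7 mM. My reckoning therefore puts summer above dusk.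

The forecast names dusk, with noon at 16.5%, autumn at 21.5%, dusk at 55%, spring at 30.5% and summer at 53%, on the ground that “holding back the third end groups leaves most of them for link formation”. It differs from my reckoning in the order of dusk and summer and in summer's figure.

The simulation puts summer highest at 60.4%, above dusk at 55.7%, with spring at 31.1%, autumn at 21.5% and noon at 16.1%. Summer holds 12.9 mM of links of the second sort and dusk 15.3 mM, against 13.7 mM reckoned for summer. A neighbour of noon is charged 18 mM of third end groups. Taking its second end groups to fall from 44.0 mM by about that charge, a mean of 35.0 mM, c becomes 89.3%. That gives 16.1 mM of links of the second sort and leaves 63.5% of first end groups to form links. The neighbour holds 16.1 mM of links of the second sort, with links at 11.6% and over-reaction product at 51.9%.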